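**Plan**
1. Retrosynthetic cuts: C1–C5 and C9–C10 together (3-oxidopyrylium plus allene, [5+2]) after restoring an oxygen bridge C5–O–C9 and a C6 ketone; then the pyranone back to a furan (Achmatowicz); then the furan–C5 bond (furyllithium plus aldehyde); the side chain at C13–C14, C12–O and C11–CH3 from a furylacrylic acid.
2. Enabling feature: the seven-membered ring (C1, C5–C10) carries oxygen on C9 and on C6, with C5–H between C6 and the ring fusion, and C10 bears an exocyclic CH2 next to ring-fusion C1. C5–C9 are therefore the five carbons of a 3-oxidopyrylium whose ring oxygen once bridged C9 and C5, and C1=C10=C18 is an allene.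
3. Forward order: furan with side chain, furan to pyranone, then the five- and seven-membered carbocycles in one step (temporary 8-oxabicyclo[3.2.1]octenone), cyclopentene by dehydration at C3, bridge opening, C9 inversion, C6 reduction.
4. Stereochemistry: C11 and C12 from the Evans auxiliary; C13 by Felkin–Anh reduction; C4 from methyl (S)-2-methylglycidate, which steers the cycloaddition (C1 and the bridgeheads C5/C9); C7 by equilibration; C5 by protonation with retention; C9 by Mitsunobu inversion; C6 by hydroxyl-directed hydride delivery.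

Key step: step 19

Remark: target numbering is used for every intermediate (C1/C5 ring fusion, C2=C3, C4 with its methyl, C6, C7 with side chain C11–C15, C8, C9, C10=C18; β is the face of H5). C3 (compounds 17–29) and C5/C9 (compounds 23–26) are carried as epimer mixtures that converge in steps 19 and 21 and are left undefined in the SMILES.
Assumption: methyl (S)-2-methyloxirane-2-carboxylate is taken as the commercial enantiopure source of C4.

Step 1
Reactants: 1 (E)-3-(furan-3-yl)acrylic acid; 2 (S)-4-benzyloxazolidin-2-one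
Product: 4 (S)-4-benzyl-3-[(E)-3-(furan-3-yl)acryloyl]oxazolidin-2-one, via mixed pivalic anhydride 3 (not isolated)
Conditions: t-BuCOCl, Et3N, THF, −20 °C; then 2, LiCl, rt
Reagents that add atoms: none
Why: N-acylation of the Evans oxazolidinone through the mixed pivalic anhydride attaches the chiral controller without isomerising the E-alkene; no stereocentre is formed.

Step 2
Reactants: 4 (S)-4-benzyl-3-[(E)-3-(furan-3-yl)acryloyl]oxazolidin-2-one
Product: 5 (S)-4-benzyl-3-[(S)-3-(furan-3-yl)butanoyl]oxazolidin-2-one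
Conditions: MeMgBr, CuBr·SMe2 (30 mol %), THF/Me2S, −40 → −20 °C; aq. NH4Cl
Reagents that add atoms: methylmagnesium bromide, C[Mg]Br
Why: Copper-catalysed conjugate addition of the Grignard reagent to the chelated s-cis N-enoyl imide takes place anti to the benzyl group of the auxiliary and so sets C11 with the methyl group as in the target.

Step 3
Reactants: 5 (S)-4-benzyl-3-[(S)-3-(furan-3-yl)butanoyl]oxazolidin-2-one
Product: 6 (S)-4-benzyl-3-[(S)-3-(2-bromofuran-3-yl)butanoyl]oxazolidin-2-one
Conditions: NBS, DMF, −20 → 0 °C, dark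
Reagents that add atoms: N-bromosuccinimide, BrN1C(=O)CCC1=O
Why: Electrophilic aromatic bromination of a 3-alkylfuran goes to the α-position next to the alkyl group (the future C6), which gives a regiodefined handle for metalation before any bromine-sensitive alkene is present.

Step 4
Reactants: 6 (S)-4-benzyl-3-[(S)-3-(2-bromofuran-3-yl)butanoyl]oxazolidin-2-one
Product: 8 (S)-4-benzyl-3-[(2S,3R)-3-(2-bromofuran-3-yl)-2-hydroxybutanoyl]oxazolidin-2-one, via sodium enolate 7 (not isolated)
Conditions: NaN(SiMe3)2, THF, −78 °C; then 3-phenyl-2-(phenylsulfonyl)oxaziridine, −78 °C; AcOH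
Reagents that add atoms: 3-phenyl-2-(phenylsulfonyl)oxaziridine, O=S(=O)(N1OC1c1ccccc1)c1ccccc1
Why: Evans enolate hydroxylation with the Davis oxaziridine: the chelated Z sodium enolate is oxidised on the face opposite to the benzyl group, which gives the 12S alcohol syn to the C11 methyl group.

Step 5
Reactants: 8 (S)-4-benzyl-3-[(2S,3R)-3-(2-bromofuran-3-yl)-2-hydroxybutanoyl]oxazolidin-2-one
Product: 9 (2S,3R)-3-(2-bromofuran-3-yl)-2-hydroxy-N-methoxy-N-methylbutanamide
Conditions: MeNHOMe·HCl, AlMe3, CH2Cl2, 0 °C → rt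
Reagents that add atoms: N,O-dimethylhydroxylamine hydrochloride, CNOC.Cl
Why: Weinreb transamidation with the aluminium amide opens the imide at the exocyclic carbonyl only and returns the auxiliary while leaving both stereocentres untouched.

Step 6
Reactants: 9 (2S,3R)-3-(2-bromofuran-3-yl)-2-hydroxy-N-methoxy-N-methylbutanamide
Product: 10 (2S,3R)-3-(2-bromofuran-3-yl)-N-methoxy-N-methyl-2-(triethylsilyloxy)butanamide
Conditions: Et3SiCl, imidazole, DMF, 0 °C → rt
Reagents that add atoms: chlorotriethylsilane, CC[Si](Cl)(CC)CC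
Why: Routine silylation of the secondary alcohol, the triethylsilyl ether being non-chelating (needed in step 8) and the most labile silyl group of the route.

Step 7
Reactants: 10 (2S,3R)-3-(2-bromofuran-3-yl)-N-methoxy-N-methyl-2-(triethylsilyloxy)butanamide
Product: 11 (2R,3S)-2-(2-bromofuran-3-yl)-6-methyl-3-(triethylsilyloxy)hept-5-en-4-one
Conditions: Me2C=CHMgBr, THF, 0 °C; aq. NH4Cl
Reagents that add atoms: 2-methylprop-1-enylmagnesium bromide, CC(C)=C[Mg]Br
Why: Weinreb ketone synthesis, in which the chelated tetrahedral intermediate stops the Grignard addition at the enone stage.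

Step 8
Reactants: 11 (2R,3S)-2-(2-bromofuran-3-yl)-6-methyl-3-(triethylsilyloxy)hept-5-en-4-one
Product: 12 (2R,3S,4S)-2-(2-bromofuran-3-yl)-6-methyl-3-(triethylsilyloxy)hept-5-en-4-ol
Conditions: LiBH(s-Bu)3, THF, −78 °C; aq. NH4Cl
Reagents that add atoms: none
Why: Felkin–Anh 1,2-reduction of the α-silyloxy enone by the bulky trialkylborohydride (the β,β-disubstituted alkene resists 1,4-addition) delivers hydride anti to the silyloxy group and gives the 12,13-syn diol derivative, that is 13S.

Step 9
Reactants: 12 (2R,3S,4S)-2-(2-bromofuran-3-yl)-6-methyl-3-(triethylsilyloxy)hept-5-en-4-ol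
Product: 13 2-bromo-3-[(2R,3S,4S)-6-methyl-3,4-bis(triethylsilyloxy)hept-5-en-2-yl]furan
Conditions: Et3SiOTf, 2,6-lutidine, CH2Cl2, −78 °C
Reagents that add atoms: triethylsilyl trifluoromethanesulfonate, CC[Si](CC)(CC)OS(=O)(=O)C(F)(F)F
Why: Silyl triflate silylation of the hindered allylic alcohol under buffered conditions completes the side-chain fragment.

Step 10
Reactants: 14 methyl (S)-2-methyloxirane-2-carboxylate
Product: 15 methyl (S)-2,3-dihydroxy-2-methylpropanoate
Conditions: H2O, HClO4 (cat.), THF, 0 °C → rt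
Reagents that add atoms: water, O
Why: Acid-catalysed epoxide hydrolysis takes place at the primary carbon because the tertiary carbon is deactivated by the ester, so the C4 stereocentre is carried over from the glycidate unchanged.

Step 11
Reactants: 15 methyl (S)-2,3-dihydroxy-2-methylpropanoate
Product: 16 methyl (S)-2-hydroxy-2-methyl-3-oxopropanoate
Conditions: SO3·pyridine, DMSO, i-Pr2NEt, CH2Cl2, 0 °C
Reagents that add atoms: none
Why: Parikh–Doering (activated DMSO) oxidation converts the primary alcohol into the aldehyde and cannot touch the tertiary carbinol, and the aldehyde has no α-hydrogen and cannot epimerise.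

Step 12
Reactants: 16 methyl (S)-2-hydroxy-2-methyl-3-oxopropanoate
Product: 17 methyl (2S)-2,3-dihydroxy-2-methylhex-5-ynoate (C3 epimers)
Conditions: HC≡CCH2Br, Zn, THF/sat. aq. NH4Cl, 0 °C → rt
Reagents that add atoms: propargyl bromide, BrCC#C
Why: Barbier propargylation, the allenylzinc bromide formed in the flask adding by SE2' to give the homopropargylic alcohol; the new C3 carbinol may form as a mixture because it becomes sp2 in step 21.

Step 13
Reactants: 17 methyl (2S)-2,3-dihydroxy-2-methylhex-5-ynoate
Product: 18 methyl (2S)-2,3-bis(tert-butyldimethylsilyloxy)-2-methylhex-5-ynoate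
Conditions: t-BuMe2SiOTf, 2,6-lutidine, CH2Cl2, 0 °C → rt
Reagents that add atoms: tert-butyldimethylsilyl trifluoromethanesulfonate, CC(C)(C)[Si](C)(C)OS(=O)(=O)C(F)(F)F
Why: Silyl triflate silylation protects the secondary and the tertiary hydroxyl in one operation, the tertiary silyl ether at C4 being the control element of step 19.

Step 14
Reactants: 18 methyl (2S)-2,3-bis(tert-butyldimethylsilyloxy)-2-methylhex-5-ynoate
Product: 20 methyl (2S)-2,3-bis(tert-butyldimethylsilyloxy)-2-methylhepta-5,6-dienoate, via Mannich base 19 (not isolated)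
Conditions: (CH2O)n, CuI (cat.), (c-C6H11)2NH, dioxane, reflux
Reagents that add atoms: formaldehyde (as paraformaldehyde), C=O
Why: Crabbé homologation (Mannich reaction of the alkyne, then 1,5-hydride transfer with loss of the imine) turns the terminal alkyne into the terminal allene C1=C10=C18.

Step 15
Reactants: 20 methyl (2S)-2,3-bis(tert-butyldimethylsilyloxy)-2-methylhepta-5,6-dienoate
Product: 21 (2S)-2,3-bis(tert-butyldimethylsilyloxy)-2-methylhepta-5,6-dienal
Conditions: i-Bu2AlH, CH2Cl2, −78 °C; aq. potassium sodium tartrate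
Reagents that add atoms: none
Why: i-Bu2AlH reduction of the α-silyloxy ester at low temperature stops at the aldehyde because the aluminium hemiacetal survives until work-up.

Step 16
Reactants: 13 2-bromo-3-[(2R,3S,4S)-6-methyl-3,4-bis(triethylsilyloxy)hept-5-en-2-yl]furan; 21 (2S)-2,3-bis(tert-butyldimethylsilyloxy)-2-methylhepta-5,6-dienal
Product: 23 furfuryl alcohol (C5 carbinol; mixture at C5 and C3), via 2-furyllithium 22 (not isolated)
Conditions: 13, t-BuLi, Et2O, −78 °C; then 21, −78 °C; aq. NH4Cl
Reagents that add atoms: none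
Why: Bromine–lithium exchange generates the 2-furyllithium at the brominated position only and it adds to the non-enolisable aldehyde, the new C5 carbinol being formed as a mixture that is erased in step 19.

Step 17
Reactants: 23 furfuryl alcohol
Product: 24 pyranone hemiacetal (6-hydroxy-2H-pyran-3(6H)-one)
Conditions: t-BuOOH, VO(acac)2 (cat.), CH2Cl2, 0 °C → rt
Reagents that add atoms: tert-butyl hydroperoxide, CC(C)(C)OO
Why: Achmatowicz oxidative ring expansion of the furfuryl alcohol, the hydroxyl-directed vanadium-catalysed hydroperoxide oxidation sparing the allene and the trisubstituted alkene.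

Step 18
Reactants: 24 pyranone hemiacetal
Product: 26 pyranone triacetate, via pyranone triol 25 (not isolated)
Conditions: HF·pyridine, excess pyridine, THF, 0 °C; then Ac2O, DMAP, pyridine, CH2Cl2, 0 °C → rt
Reagents that add atoms: acetic anhydride, CC(=O)OC(C)=O
Why: Pyridine-buffered fluoride removes only the two secondary triethylsilyl ethers without ionising the hemiacetal, and a single acetylation then installs both acetates of the target and the anomeric leaving group for step 19.

Step 19
Reactants: 26 pyranone triacetate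
Product: 28 oxygen-bridged cycloadduct, via oxidopyrylium ylide 27 (not isolated)
Conditions: DBU, MeCN (0.005 M), rt → 60 °C
Reagents that add atoms: none
Why: DBU removes acetic acid from the 6-acetoxypyranone to give the 3-oxidopyrylium ylide 27, whose termini C5 and C9 add suprafacially in a concerted, asynchronous [5+2] cycloaddition to the proximal C1=C10 π bond of the tethered allene. The closest known reaction type is the intramolecular oxidopyrylium–alkene [5+2] cycloaddition with a three-atom tether, and allenes serve as two-carbon partners in the same way in related [5+2] and carbonyl ylide cycloadditions. The cyclopentane closes by C5–C1 bond formation in a 5-exo sense through the tether C4–C3–C2, and the seven-membered carbocycle C1–C5–C6–C7–C8–C9–C10 closes by C9–C10 bond formation onto the central allene carbon, which leaves C10=C18 exocyclic and the ring oxygen as the C5–O–C9 bridge. C1 is set by the tether, which can only span the bridgehead exo (syn to the oxygen bridge, H1 anti to it); C5 and C9 are set relative to C4 by the face of the ylide that is attacked, the C4 stereocentre placing its silyloxy group on the side of the ring oxygen and its methyl group next to the oxido group (allylic strain and lone-pair repulsion with the oxido oxygen). The step needs the proximal and not the terminal allene π bond, which the preference for five-membered ring closure and the higher substitution of that bond should secure, and cycloaddition in place of ylide dimerisation, which high dilution secures.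

Step 20
Reactants: 28 oxygen-bridged cycloadduct
Product: 29 3-hydroxy cycloadduct (4-OTBS retained)
Conditions: HF·pyridine, pyridine, THF, rt
Reagents that add atoms: none
Why: Fluoride desilylation in which the secondary silyl ether at C3 is cleaved far faster than the tertiary one at C4, which unveils the only free hydroxyl of the molecule.

Step 21
Reactants: 29 3-hydroxy cycloadduct
Product: 30 cyclopentene cycloadduct (C2=C3)
Conditions: Ph2S[OC(CF3)2Ph]2, CH2Cl2, 0 °C → rt
Reagents that add atoms: none
Why: Martin sulfurane dehydration (E2 through the alkoxysulfonium ion) can remove a proton only from C2 because C4 is quaternary, which gives the C2=C3 alkene of the cyclopentene.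

Step 22
Reactants: 30 cyclopentene cycloadduct
Product: 32 saturated bridged ketone (side chain exo), via 7-epi ketone 31 (not isolated)
Conditions: [(Ph3P)CuH]6, toluene, H2O, rt; then DBU, CH2Cl2, rt
Reagents that add atoms: none
Why: Conjugate reduction by the copper hydride is selective for the enone over isolated alkenes and esters, and base equilibration of the only enolisable centre then places the C7 side chain equatorial and exo (syn to the oxygen bridge), the configuration of the target.

Step 23
Reactants: 32 saturated bridged ketone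
Product: 34 trans-fused 9β-hydroxy-6-ketone, via samarium enolate 33 (not isolated)
Conditions: SmI2, THF/MeOH, −78 °C
Reagents that add atoms: none
Why: SmI2 reduction of the α-alkoxy ketone (ketyl, loss of the C5 alkoxide, second electron transfer) opens the oxygen bridge to the 9-hydroxy enolate, and protonation at C5 on the face just vacated by the oxygen, relayed by the samarium-bound C9 alkoxide and methanol, should give the trans ring fusion with retention.

Step 24
Reactants: 34 trans-fused 9β-hydroxy-6-ketone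
Product: 35 9α-chloroacetate of the 6-ketone
Conditions: ClCH2CO2H, PPh3, DIAD, toluene, 0 °C → rt
Reagents that add atoms: chloroacetic acid, OC(=O)CCl
Why: Mitsunobu reaction with chloroacetic acid inverts the allylic C9 carbinol by SN2 attack on the less hindered α-face, which corrects the one centre that the bridged cycloadduct necessarily carries epimeric to the target.

Step 25
Reactants: 35 9α-chloroacetate of the 6-ketone
Product: 36 9α-hydroxy-6-ketone
Conditions: thiourea, NaHCO3, EtOH, 50 °C
Reagents that add atoms: none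
Why: Thiourea cleaves the chloroacetate by S-alkylation and cyclisation under conditions that leave the two acetates and the enolisable ketone untouched.

Step 26
Reactants: 36 9α-hydroxy-6-ketone
Product: 37 4-O-tert-butyldimethylsilyl ether of the target
Conditions: Me4NBH(OAc)3, MeCN/AcOH, −20 °C
Reagents that add atoms: none
Why: Hydroxyl-directed triacetoxyborohydride reduction (Saksena–Evans type), in which exchange of acetate for the 9α-hydroxyl lets hydride cross the ring to the α-face of C6, also the face anti to the C7 side chain, and gives the 6β-alcohol.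

Step 27
Reactants: 37 4-O-tert-butyldimethylsilyl ether of the target
Product: 38 target CNP0269663.3
Conditions: HF·pyridine, pyridine, THF, rt → 40 °C
Reagents that add atoms: none
Why: Fluoride cleavage of the tertiary silyl ether under buffered, non-basic conditions leaves the acetates and the allylic alcohols intact and gives the target.

**Compound list**
1 | (E)-3-(furan-3-yl)acrylic acid | OC(=O)/C=C/c1ccoc1 | starting material
2 | (S)-4-benzyloxazolidin-2-one | O=C1N[C@@H](Cc2ccccc2)CO1 | starting material
3 | (E)-3-(furan-3-yl)acrylic pivalic anhydride | CC(C)(C)C(=O)OC(=O)/C=C/c1ccoc1 | intermediate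
4 | (S)-4-benzyl-3-[(E)-3-(furan-3-yl)acryloyl]oxazolidin-2-one | O=C(/C=C/c1ccoc1)N1[C@@H](Cc2ccccc2)COC1=O | intermediate
5 | (S)-4-benzyl-3-[(S)-3-(furan-3-yl)butanoyl]oxazolidin-2-one | C[C@H](c1ccoc1)CC(=O)N1[C@@H](Cc2ccccc2)COC1=O | intermediate
6 | (S)-4-benzyl-3-[(S)-3-(2-bromofuran-3-yl)butanoyl]oxazolidin-2-one | C[C@H](c1ccoc1Br)CC(=O)N1[C@@H](Cc2ccccc2)COC1=O | intermediate
7 | sodium (Z)-enolate of 6 | C[C@H](c1ccoc1Br)/C=C(\[O-])N1[C@@H](Cc2ccccc2)COC1=O.[Na+] | intermediate
8 | (S)-4-benzyl-3-[(2S,3R)-3-(2-bromofuran-3-yl)-2-hydroxybutanoyl]oxazolidin-2-one | C[C@H](c1ccoc1Br)[C@H](O)C(=O)N1[C@@H](Cc2ccccc2)COC1=O | intermediate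
9 | (2S,3R)-3-(2-bromofuran-3-yl)-2-hydroxy-N-methoxy-N-methylbutanamide | C[C@H](c1ccoc1Br)[C@H](O)C(=O)N(C)OC | intermediate
10 | (2S,3R)-3-(2-bromofuran-3-yl)-N-methoxy-N-methyl-2-(triethylsilyloxy)butanamide | C[C@H](c1ccoc1Br)[C@H](O[Si](CC)(CC)CC)C(=O)N(C)OC | intermediate
11 | (2R,3S)-2-(2-bromofuran-3-yl)-6-methyl-3-(triethylsilyloxy)hept-5-en-4-one | C[C@H](c1ccoc1Br)[C@H](O[Si](CC)(CC)CC)C(=O)C=C(C)C | intermediate
12 | (2R,3S,4S)-2-(2-bromofuran-3-yl)-6-methyl-3-(triethylsilyloxy)hept-5-en-4-ol | C[C@H](c1ccoc1Br)[C@H](O[Si](CC)(CC)CC)[C@H](C=C(C)C)O | intermediate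
13 | 2-bromo-3-[(2R,3S,4S)-6-methyl-3,4-bis(triethylsilyloxy)hept-5-en-2-yl]furan | C[C@H](c1ccoc1Br)[C@H](O[Si](CC)(CC)CC)[C@H](C=C(C)C)O[Si](CC)(CC)CC | intermediate
14 | methyl (S)-2-methyloxirane-2-carboxylate | COC(=O)[C@]1(C)CO1 | starting material
15 | methyl (S)-2,3-dihydroxy-2-methylpropanoate | COC(=O)[C@@](C)(O)CO | intermediate
16 | methyl (S)-2-hydroxy-2-methyl-3-oxopropanoate | COC(=O)[C@@](C)(O)C=O | intermediate
17 | methyl (2S)-2,3-dihydroxy-2-methylhex-5-ynoate (C3 epimers) | COC(=O)[C@@](C)(O)C(O)CC#C | intermediate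
18 | methyl (2S)-2,3-bis(tert-butyldimethylsilyloxy)-2-methylhex-5-ynoate | COC(=O)[C@@](C)(O[Si](C)(C)C(C)(C)C)C(O[Si](C)(C)C(C)(C)C)CC#C | intermediate
19 | methyl (2S)-2,3-bis(tert-butyldimethylsilyloxy)-7-(dicyclohexylamino)-2-methylhept-5-ynoate (Mannich base) | COC(=O)[C@@](C)(O[Si](C)(C)C(C)(C)C)C(O[Si](C)(C)C(C)(C)C)CC#CCN(C1CCCCC1)C1CCCCC1 | intermediate
20 | methyl (2S)-2,3-bis(tert-butyldimethylsilyloxy)-2-methylhepta-5,6-dienoate | COC(=O)[C@@](C)(O[Si](C)(C)C(C)(C)C)C(O[Si](C)(C)C(C)(C)C)CC=C=C | intermediate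
21 | (2S)-2,3-bis(tert-butyldimethylsilyloxy)-2-methylhepta-5,6-dienal | O=C[C@@](C)(O[Si](C)(C)C(C)(C)C)C(O[Si](C)(C)C(C)(C)C)CC=C=C | intermediate
22 | {3-[(2R,3S,4S)-6-methyl-3,4-bis(triethylsilyloxy)hept-5-en-2-yl]furan-2-yl}lithium | C[C@H](c1ccoc1[Li])[C@H](O[Si](CC)(CC)CC)[C@H](C=C(C)C)O[Si](CC)(CC)CC | intermediate
23 | furfuryl alcohol: 1-{3-[(2R,3S,4S)-6-methyl-3,4-bis(triethylsilyloxy)hept-5-en-2-yl]furan-2-yl}-2,3-bis(tert-butyldimethylsilyloxy)-2-methylhepta-5,6-dien-1-ol (C4 as in 21; C5 and C3 epimers) | C[C@H](c1ccoc1C(O)[C@@](C)(O[Si](C)(C)C(C)(C)C)C(O[Si](C)(C)C(C)(C)C)CC=C=C)[C@H](O[Si](CC)(CC)CC)[C@H](C=C(C)C)O[Si](CC)(CC)CC | intermediate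
24 | pyranone hemiacetal: 6-hydroxy-2H-pyran-3(6H)-one with the 1,2-bis(tert-butyldimethylsilyloxy)-1-methylhexa-4,5-dienyl group (C4 as in 21) at pyran C-2 (C5) and the (11R,12S,13S)-bis(triethylsilyloxy) side chain at pyran C-4 (C7) | OC1C=C([C@@H](C)[C@H](O[Si](CC)(CC)CC)[C@H](C=C(C)C)O[Si](CC)(CC)CC)C(=O)C(O1)[C@@](C)(O[Si](C)(C)C(C)(C)C)C(O[Si](C)(C)C(C)(C)C)CC=C=C | intermediate
25 | pyranone triol: 24 with free 12-OH and 13-OH | OC1C=C([C@@H](C)[C@H](O)[C@H](C=C(C)C)O)C(=O)C(O1)[C@@](C)(O[Si](C)(C)C(C)(C)C)C(O[Si](C)(C)C(C)(C)C)CC=C=C | intermediate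
26 | pyranone triacetate: 6-acetoxy-2H-pyran-3(6H)-one with 12,13-diacetate side chain | CC(=O)OC1C=C([C@@H](C)[C@H](OC(C)=O)[C@H](C=C(C)C)OC(C)=O)C(=O)C(O1)[C@@](C)(O[Si](C)(C)C(C)(C)C)C(O[Si](C)(C)C(C)(C)C)CC=C=C | intermediate
27 | 3-oxidopyrylium ylide (ring carbons C5–C9; tether at C5; diacetate side chain at C7) | [O-]c1c([C@@H](C)[C@H](OC(C)=O)[C@H](C=C(C)C)OC(C)=O)cc[o+]c1[C@@](C)(O[Si](C)(C)C(C)(C)C)C(O[Si](C)(C)C(C)(C)C)CC=C=C | intermediate
28 | oxygen-bridged cycloadduct: 5,9-epoxy bridge on the β-face; C6 ketone; C7=C8; C10=C18 exocyclic; cyclopentane C1–C5 fused exo with H1 α; 3,4-bis-OTBS; 12,13-diacetate | C=C1[C@@H](O3)C=C([C@@H](C)[C@H](OC(C)=O)[C@H](C=C(C)C)OC(C)=O)C(=O)[C@]32[C@H]1CC(O[Si](C)(C)C(C)(C)C)[C@]2(C)O[Si](C)(C)C(C)(C)C | intermediate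
29 | 3-hydroxy cycloadduct (28 with free 3-OH; 4-OTBS retained) | C=C1[C@@H](O3)C=C([C@@H](C)[C@H](OC(C)=O)[C@H](C=C(C)C)OC(C)=O)C(=O)[C@]32[C@H]1CC(O)[C@]2(C)O[Si](C)(C)C(C)(C)C | intermediate
30 | cyclopentene cycloadduct (C2=C3; otherwise as 28) | C=C1[C@@H](O3)C=C([C@@H](C)[C@H](OC(C)=O)[C@H](C=C(C)C)OC(C)=O)C(=O)[C@]32[C@H]1C=C[C@]2(C)O[Si](C)(C)C(C)(C)C | intermediate
31 | 7-epi saturated bridged ketone (7,8-dihydro-30; side chain endo) | C=C1[C@@H](O3)C[C@H]([C@@H](C)[C@H](OC(C)=O)[C@H](C=C(C)C)OC(C)=O)C(=O)[C@]32[C@H]1C=C[C@]2(C)O[Si](C)(C)C(C)(C)C | intermediate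
32 | saturated bridged ketone (7,8-dihydro-30; side chain exo and syn to the oxygen bridge) | C=C1[C@@H](O3)C[C@@H]([C@@H](C)[C@H](OC(C)=O)[C@H](C=C(C)C)OC(C)=O)C(=O)[C@]32[C@H]1C=C[C@]2(C)O[Si](C)(C)C(C)(C)C | intermediate
33 | samarium enolate (C5=C6–O–SmI2; 9β-O–SmI2) | C=C1[C@@H](O[Sm](I)I)C[C@@H]([C@@H](C)[C@H](OC(C)=O)[C@H](C=C(C)C)OC(C)=O)C(O[Sm](I)I)=C2[C@H]1C=C[C@]2(C)O[Si](C)(C)C(C)(C)C | intermediate
34 | trans-fused 9β-hydroxy-6-ketone (H1 α; H5 β; 9-epi to the target; 4-OTBS; 12,13-diacetate) | C=C1[C@@H](O)C[C@@H]([C@@H](C)[C@H](OC(C)=O)[C@H](C=C(C)C)OC(C)=O)C(=O)[C@H]2[C@H]1C=C[C@]2(C)O[Si](C)(C)C(C)(C)C | intermediate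
35 | 9α-chloroacetate of the 6-ketone | C=C1[C@H](OC(=O)CCl)C[C@@H]([C@@H](C)[C@H](OC(C)=O)[C@H](C=C(C)C)OC(C)=O)C(=O)[C@H]2[C@H]1C=C[C@]2(C)O[Si](C)(C)C(C)(C)C | intermediate
36 | 9α-hydroxy-6-ketone | C=C1[C@H](O)C[C@@H]([C@@H](C)[C@H](OC(C)=O)[C@H](C=C(C)C)OC(C)=O)C(=O)[C@H]2[C@H]1C=C[C@]2(C)O[Si](C)(C)C(C)(C)C | intermediate
37 | 4-O-tert-butyldimethylsilyl ether of the target | C=C1[C@H](O)C[C@@H]([C@@H](C)[C@H](OC(C)=O)[C@H](C=C(C)C)OC(C)=O)[C@@H](O)[C@H]2[C@H]1C=C[C@]2(C)O[Si](C)(C)C(C)(C)C | intermediate
38 | CNP0269663.3 | C=C1[C@H](O)C[C@@H]([C@@H](C)[C@H](OC(C)=O)[C@H](C=C(C)C)OC(C)=O)[C@@H](O)[C@H]2[C@H]1C=C[C@]2(C)O | target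

Total step count: 27. Longest linear sequence: 21 steps (steps 1–9 and 16–27); aldehyde 21 is made in 6 steps (steps 10–15).

**Steps most likely to fail**

Step 19: the allene may fold onto either face of the ylide with too little discrimination, since the C4 silyl ether is the only control element, and slow ring closure would let the ylide dimerise. Fallback: control by a catalyst in place of the substrate. It sets out from 24: acylation of the anomeric hydroxyl with 4-(methylthio)benzoyl chloride (Et3N, DMAP) should give the anomeric 4-(methylthio)benzoate F1; HF·pyridine and then Ac2O as in step 18 should give the 12,13-diacetate F2. F2 is then cyclised with a chiral primary aminothiourea and an achiral thiourea co-catalyst (aminopyrylium formation with carboxylate binding, established for intramolecular oxidopyrylium [5+2] cycloadditions), using the catalyst antipode matched to the C4-directed sense. The fallback comes back to the route at 28.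

Step 23: the enolate may be protonated on the exposed α-face of C5, which would give the cis ring fusion. Fallback: thermodynamic in place of kinetic control. It sets out from 32: the cis-fused 5-epi hydroxy ketone F3 formed in the SmI2 reaction is collected and equilibrated through its enol with DBU in toluene, the trans-fused isomer being the one that keeps C6 anti to the bulky C4 silyloxy group. It comes back at 34.

Step 26: hydride may reach C6 without transannular direction and from the β-face, which would give the 6α-alcohol. Fallback: catalyst control and a changed order of steps. It sets out from 35, which has no free hydroxyl: reduction with catecholborane and the matched antipode of the 2-methyl-CBS-oxazaborolidine (Corey–Bakshi–Shibata reduction) should give the 6β-alcohol 9α-chloroacetate F4, and thiourea/NaHCO3 as in step 25 then brings it back to the route at 37.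

**Further compounds**
F1 | step 19 | anomeric 4-(methylthio)benzoate of hemiacetal 24 (12,13-bis-OTES) | CSc1ccc(cc1)C(=O)OC1C=C([C@@H](C)[C@H](O[Si](CC)(CC)CC)[C@H](C=C(C)C)O[Si](CC)(CC)CC)C(=O)C(O1)[C@@](C)(O[Si](C)(C)C(C)(C)C)C(O[Si](C)(C)C(C)(C)C)CC=C=C
F2 | step 19 | anomeric 4-(methylthio)benzoate with 12,13-diacetate side chain | CSc1ccc(cc1)C(=O)OC1C=C([C@@H](C)[C@H](OC(C)=O)[C@H](C=C(C)C)OC(C)=O)C(=O)C(O1)[C@@](C)(O[Si](C)(C)C(C)(C)C)C(O[Si](C)(C)C(C)(C)C)CC=C=C
F3 | step 23 | cis-fused 5-epi isomer of 34 | C=C1[C@@H](O)C[C@@H]([C@@H](C)[C@H](OC(C)=O)[C@H](C=C(C)C)OC(C)=O)C(=O)[C@@H]2[C@H]1C=C[C@]2(C)O[Si](C)(C)C(C)(C)C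
F4 | step 26 | 6β-hydroxy 9α-chloroacetate (4-OTBS) | C=C1[C@H](OC(=O)CCl)C[C@@H]([C@@H](C)[C@H](OC(C)=O)[C@H](C=C(C)C)OC(C)=O)[C@@H](O)[C@H]2[C@H]1C=C[C@]2(C)O[Si](C)(C)C(C)(C)C
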